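## The problem

Target 15 consists of two carbocycles that share only one methylene carbon. C-4 of a 3,5-dihydroxycyclohexa-2,4-dien-1-one (ring A, the enol form of a 2-acylcyclohexane-1,3,5-trione) is joined through CH2 to C-1 of a cyclopentane (ring B). The five stereocentres form three groups: the three contiguous centres of ring B (C-1 carrying the methylene, the methyl carbinol C-2, the isopropenyl carbon C-5; CH2 and OH cis, isopropenyl trans to the CH2), the quaternary C-6 of ring A (methyl and prenyl), and the (S)-centre next to the acyl carbonyl. The methylene hinge and the flat, tautomerising enol system insulate these groups, so none can direct another and each needs its own source of chirality. Inside ring B the three centres are adjacent, so one bond-forming sequence can relay them. C-6 of ring A is the hardest centre: its two faces differ only in what sits two atoms away (acyl against hydrogen), and no reagent-controlled solution is established for it. The molecule tolerates little. Ring A is an acidic, chelating β-triketone. The tertiary alcohol is β to the hinge carbon and is lost by dehydration or retro-aldol cleavage whenever that carbon is a carbonyl. The isopropenyl and prenyl double bonds exclude hydrogenation, peracids and strong acid, and the side-chain centre is α to a ketone. The feature that opens the synthesis is the pattern of ring B: C-5, C-1 and C-2 are the β-carbon, the α-carbon and the carbinol carbon of a conjugate addition–aldol product. Ring B therefore unravels to an achiral, open-chain 6-oxohept-2-enoate whose ester carbon is the hinge methylene.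

## Retrosynthesis

**15 to 7 and 13.** The first cut is the bond between C-4 of ring A and the hinge methylene. It gives two pieces of similar size, hydroxy aldehyde 7 and acyl trione 13, and it uses the innate polarity of both: C-4 of 13 is the only acidic C–H of a cyclic β-dicarbonyl system, and the hinge carbon of 7 is a carbonyl. The neighbouring cut, between the methylene and C-1 of ring B, would require C-alkylation of 13 by a β-branched primary electrophile, which goes to oxygen. The forward reaction is a reductive alkylation through alkylidene trione 14. It must run near neutrality and at room temperature, because 7 is a β-hydroxy aldehyde, and it must leave both alkenes and the triketone untouched.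

**7 to 6 to 5.** No skeletal bond is cut here; the hinge carbon is taken back from aldehyde through diol 6 to ester 5. The ester is what the ring-forming step delivers, 6 is a stable storage form, and 7 is made last and used at once. The oxidation only has to distinguish a primary from a tertiary alcohol, but it must not be basic.

**5 to 3 and 4.** Two bonds are cut together: C-5 to isopropenyl and C-1 to C-2. Cutting only the aldol bond would call for an ester enolate next to a more acidic methyl ketone, which cannot be made by deprotonation; conjugate addition of the isopropenyl group generates exactly that enolate, regiospecifically, at the moment it is needed. The precursors are the achiral keto-enoate 3 and boronate 4, so ring B and all three of its stereocentres come from a catalyst. The forward reaction has to select one face of the enoate, cyclise before the enolate is protonated, and place hydroxyl cis and isopropenyl trans to the ester.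

**3 to 1 and 2.** The C2=C3 double bond of 3 is cut by cross-metathesis logic to hex-5-en-2-one 1 and ethyl acrylate 2. Both are commodity chemicals, and the alternative, a phosphonate olefination of 4-oxopentanal, would need a less accessible aldehyde. Only (E)-selectivity is asked of the forward step.

**13 to 11 and 12.** The bond between C-6 and the prenyl group is cut, which re-aromatises ring A to acylphloroglucinol 11, with prenyl bromide 12 as the electrophile. Cutting the methyl group instead would leave a prenylated acylphloroglucinol that must itself be made by a less selective prenylation. The forward reaction is an alkylative dearomatisation at the ring carbon that already bears methyl. No element controls which face is attacked, so the plan accepts both C-6 epimers. They are diastereomers because of the (S) side chain, and they are separated before the convergent step.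

**11 to 9 and 10 (from 8).** The aryl–acyl bond is cut to 2-methylphloroglucinol 9 and acid chloride 10, which is made from (S)-2-methylbutanoic acid 8. The two free positions of 9 are equivalent, so one ketone results. The side-chain stereocentre comes from the chiral pool and only has to survive the acylation.

## Roads not taken

**Alternative 1:** Ring B from the chiral pool by ring contraction.
- Cut and key step: the ring double bond of (R)-limonene A1 is cleaved to the keto aldehyde (3R)-6-oxo-3-(prop-1-en-2-yl)heptanal A2. Amine-catalysed aldol condensation (piperidinium acetate) then joins the aldehyde α-carbon to the ketone carbon and gives the enal (5S)-2-methyl-5-(prop-1-en-2-yl)cyclopent-1-ene-1-carbaldehyde A3.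
- Merits: two or three steps from a bulk terpene; the isopropenyl centre is bought with secure configuration; no transition metal; the hinge carbon is already an aldehyde.
- Weak points: the condensation removes the two centres the target needs beside the isopropenyl carbon. The tertiary alcohol and the C-1 hydrogen must be put back by a net hydration of a tetrasubstituted conjugated double bond, hydroxyl trans to isopropenyl and cis to the formyl group, without touching the isopropenyl alkene. This means several further steps at fully substituted carbons, with uncertain regiochemistry. A3 is also the dehydration product of 7, so this road runs against the thermodynamic slope.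
- Comparison: in cost, scale and certainty of absolute configuration this road is better. The chosen plan sets against it that one operation creates all three ring B centres at the right oxidation levels and reaches 7 in four steps.

**Alternative 2:** Three-component conjugate addition and Mannich trapping on a preformed ring.
- Cut and key step: the isopropenyl–ring bond and the ring–CH2 bond are cut. Isopropenylmagnesium bromide A5 adds to cyclopent-2-en-1-one A4 under CuBr·SMe2 with a chiral diphosphine, and the magnesium enolate is trapped with N,N-dimethylmethaniminium iodide (Eschenmoser's salt) A6. The product is (2R,3R)-2-[(dimethylamino)methyl]-3-(prop-1-en-2-yl)cyclopentan-1-one A7.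
- Merits: convergent; two trans ring centres and the hinge carbon in one flask. After quaternisation and elimination to the exocyclic enone (3S)-2-methylidene-3-(prop-1-en-2-yl)cyclopentan-1-one A8, trione 13 could be joined by conjugate addition. That union avoids the elimination-prone β-hydroxy aldehyde 7, a real advantage over the chosen plan.
- Weak points: cyclopentenone is among the least selective acceptors for copper-catalysed enantioselective Grignard addition, and alkenyl Grignard reagents are poorer donors than alkyl ones. The carbinol centre is missing. It must come from methyl addition to the ketone, either before the union (which then needs substitution at a hindered primary carbon) or after it (a methyl organometallic in the presence of the acidic triketone, with only 1,2-induction for the face).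
- Comparison: the chosen plan pays with a delicate last step, but it fixes the carbinol together with the other two centres.

**Alternative 3:** Ene cyclisation of an acyclic terpene alcohol.
- Cut and key step: the bond between the internal alkyne carbon and C-6 of (3R)-3,7-dimethyloct-6-en-1-yn-3-ol ((R)-dehydrolinalool) A9 is formed in an intramolecular Alder-ene reaction (thermal, or Pd(OAc)2-catalysed cycloisomerisation). A methyl hydrogen moves to the alkyne terminus, giving (1R,3S)-1-methyl-2-methylidene-3-(prop-1-en-2-yl)cyclopentan-1-ol A10.
- Merits: the shortest access to the ring B skeleton: one step, no reagent in the thermal version, carbinol in place, isopropenyl created by the hydrogen shift.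
- Weak points: A9 is an article of commerce as the racemate, so a resolution or an asymmetric ethynylation comes first. The carbinol–isopropenyl relationship depends on the ene transition state and is not reliably trans. In A10 the hinge carbon is an exocyclic methylene that must be functionalised beside a second 1,1-disubstituted alkene. The new C–H must also end trans to the hydroxyl, the opposite of what hydroxyl-directed delivery gives.
- Comparison: this road is shorter to the carbon skeleton. The chosen plan sets against it achiral starting materials, a hinge carbon that arrives as a carbonyl group, and a C-1 configuration fixed by the aldol geometry.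

Key step: step 2

Remark on the chemistry: the ring A compounds 13, 14 and 15 are mixtures of enol tautomers; names, SMILES and descriptors refer to the tautomer drawn.

## Route

Step 1
Reactants: 1 hex-5-en-2-one; 2 ethyl prop-2-enoate (ethyl acrylate, 3 equiv)
Product: 3 ethyl (2E)-6-oxohept-2-enoate
Conditions: second-generation Grubbs catalyst (2 mol%), CH2Cl2, 40 °C
Reagents that add atoms: none
Why: Olefin cross-metathesis of a terminal alkene with an electron-poor acrylate favours the cross product and the (E)-enoate; ethene leaves and the ketone is inert to the ruthenium carbene.

Step 2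
Reactants: 3 ethyl (2E)-6-oxohept-2-enoate; 4 4,4,5,5-tetramethyl-2-(prop-1-en-2-yl)-1,3,2-dioxaborolane (2 equiv)
Product: 5 ethyl (1S,2R,5R)-2-hydroxy-2-methyl-5-(prop-1-en-2-yl)cyclopentane-1-carboxylate
Conditions: [RhCl(C8H12)]2 (2.5 mol%), (S)-BINAP (6 mol%), KOH (20 mol%), H2O (5 equiv), 1,4-dioxane, 80 °C
Reagents that add atoms: none
Why: Proposed new method: the closest known reaction type is the rhodium–BINAP-catalysed conjugate arylation–aldol cyclisation of enones that carry a tethered ketone (a Hayashi–Miyaura addition whose rhodium enolate is caught intramolecularly); new here are the enoate as acceptor and an α-substituted alkenylboronate as donor, each known on its own in rhodium conjugate additions, as is aldol capture of ester-derived rhodium enolates by ketones in annulations of 2-acylarylboron reagents with acrylates. Mechanism: the hydroxorhodium–BINAP complex (monovalent rhodium) transmetalates with 4, the isopropenylrhodium species inserts the C2=C3 bond of 3 to give an oxa-π-allyl rhodium enolate, this enolate adds to the C-6 ketone, and water hydrolyses the rhodium aldolate to 5 and returns the hydroxo complex. The ring closes in the 5-(enolexo)-exo-trig mode. C-5 of 5 is set by the ligand: (S)-BINAP is chosen because, by the sense established for aryl transfer to (E)-enoates, it delivers the organic group to the face that is si at C-2 (re at C-3) of the enoate, which corresponds to (5R). C-1 and C-2 follow from C-5 in the aldol step: rhodium bridges the enolate and ketone oxygens in a closed Zimmerman–Traxler arrangement, which places hydroxyl cis to the ester, and allylic 1,3-strain keeps the C-3 hydrogen in the enolate plane, so the tether closes on the face opposite to isopropenyl and the ester ends trans to it. The step needs aldol addition to outrun protonation of the rhodium enolate; this is secured by the fast five-membered closure onto an unhindered methyl ketone and by holding water at a few equivalents, while 1,2-addition of the alkenylrhodium species to the ketone is slow.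

Step 3
Reactants: 5 ethyl (1S,2R,5R)-2-hydroxy-2-methyl-5-(prop-1-en-2-yl)cyclopentane-1-carboxylate
Product: 6 (1R,2R,3R)-2-(hydroxymethyl)-1-methyl-3-(prop-1-en-2-yl)cyclopentan-1-ol
Conditions: LiAlH4, THF, 0 °C to rt
Reagents that add atoms: none
Why: Hydride reduction of the ester to the primary alcohol; the tertiary alkoxide formed first is inert, no stereocentre is touched and the isolated alkene is not reduced.

Step 4
Reactants: 6 (1R,2R,3R)-2-(hydroxymethyl)-1-methyl-3-(prop-1-en-2-yl)cyclopentan-1-ol
Product: 7 (1S,2R,5R)-2-hydroxy-2-methyl-5-(prop-1-en-2-yl)cyclopentane-1-carbaldehyde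
Conditions: TEMPO (10 mol%), PhI(OAc)2 (1.1 equiv), CH2Cl2, rt
Reagents that add atoms: none
Why: Oxoammonium (TEMPO) oxidation takes the primary alcohol to the aldehyde and cannot oxidise the tertiary one; the non-basic medium should avoid dehydration, retro-aldol cleavage and epimerisation at C-1, and the aldehyde is used at once.

Step 5
Reactants: 8 (2S)-2-methylbutanoic acid; 9 2-methylbenzene-1,3,5-triol (2-methylphloroglucinol)
Product: 11 (2S)-2-methyl-1-(2,4,6-trihydroxy-3-methylphenyl)butan-1-one, via (2S)-2-methylbutanoyl chloride 10 (not isolated)
Conditions: (COCl)2, DMF (cat.), CH2Cl2, 0 °C to rt; then 9, AlCl3 (4 equiv), PhNO2, 0 °C to rt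
Reagents that add atoms: none
Why: Friedel–Crafts C-acylation of the highly activated triol, whose two free ring positions are equivalent, so one ketone forms and the acyl group deactivates the ring against a second. The acid chloride is made and used cold so that the stereocentre from the chiral pool, α to the carbonyl, is kept.

Step 6
Reactants: 11 (2S)-2-methyl-1-(2,4,6-trihydroxy-3-methylphenyl)butan-1-one; 12 1-bromo-3-methylbut-2-ene (prenyl bromide, 1.0 equiv)
Product: 13 (6R)-3,5-dihydroxy-6-methyl-6-(3-methylbut-2-en-1-yl)-2-[(2S)-2-methylbutanoyl]cyclohexa-2,4-dien-1-one
Conditions: NaOMe (2.2 equiv), MeOH, 0 °C; aq. HCl; silica gel, then preparative HPLC on amylose tris(3,5-dimethylphenylcarbamate)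
Reagents that add atoms: none
Why: Alkylative dearomatisation: in methanol the phenoxide is alkylated on carbon, and the ring carbon that already bears methyl is the more nucleophilic one, as in the geminal dialkylations that lead to filicinic-acid-type triketones. No element controls the face of attack, so both C-6 configurations form as diastereomers; the (6R) compound is isolated by chromatography and the other epimer is discarded.

Step 7
Reactants: 7 (1S,2R,5R)-2-hydroxy-2-methyl-5-(prop-1-en-2-yl)cyclopentane-1-carbaldehyde (1.2 equiv); 13 (6R)-3,5-dihydroxy-6-methyl-6-(3-methylbut-2-en-1-yl)-2-[(2S)-2-methylbutanoyl]cyclohexa-2,4-dien-1-one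
Product: 15 (6R)-3,5-dihydroxy-4-{[(1S,2R,5R)-2-hydroxy-2-methyl-5-(prop-1-en-2-yl)cyclopentyl]methyl}-6-methyl-6-(3-methylbut-2-en-1-yl)-2-[(2S)-2-methylbutanoyl]cyclohexa-2,4-dien-1-one, via alkylidene trione 14 (not isolated)
Conditions: L-proline (20 mol%), diethyl 2,6-dimethyl-1,4-dihydropyridine-3,5-dicarboxylate (Hantzsch ester, 1.2 equiv), CH2Cl2, rt
Reagents that add atoms: none
Why: Three-component reductive alkylation (amine-catalysed Knoevenagel condensation, then conjugate hydride transfer from the dihydropyridine): the only acidic C–H of 13, C-4, condenses with the iminium ion of 7, and 14 is reduced as it forms, which keeps a second trione from adding. The neutral, room-temperature medium should spare the tertiary alcohol, both alkenes and all five stereocentres; no stereocentre is created.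

## Compound list

1 | hex-5-en-2-one | CC(=O)CCC=C | starting material
2 | ethyl prop-2-enoate (ethyl acrylate) | C=CC(=O)OCC | starting material
3 | ethyl (2E)-6-oxohept-2-enoate | CCOC(=O)/C=C/CCC(C)=O | intermediate
4 | 4,4,5,5-tetramethyl-2-(prop-1-en-2-yl)-1,3,2-dioxaborolane | C=C(C)B1OC(C)(C)C(C)(C)O1 | starting material
5 | ethyl (1S,2R,5R)-2-hydroxy-2-methyl-5-(prop-1-en-2-yl)cyclopentane-1-carboxylate | C=C(C)[C@@H]1CC[C@@](C)(O)[C@H]1C(=O)OCC | intermediate
6 | (1R,2R,3R)-2-(hydroxymethyl)-1-methyl-3-(prop-1-en-2-yl)cyclopentan-1-ol | C=C(C)[C@@H]1CC[C@@](C)(O)[C@H]1CO | intermediate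
7 | (1S,2R,5R)-2-hydroxy-2-methyl-5-(prop-1-en-2-yl)cyclopentane-1-carbaldehyde | C=C(C)[C@@H]1CC[C@@](C)(O)[C@H]1C=O | intermediate
8 | (2S)-2-methylbutanoic acid | CC[C@H](C)C(=O)O | starting material
9 | 2-methylbenzene-1,3,5-triol (2-methylphloroglucinol) | Cc1c(O)cc(O)cc1O | starting material
10 | (2S)-2-methylbutanoyl chloride | CC[C@H](C)C(=O)Cl | intermediate
11 | (2S)-2-methyl-1-(2,4,6-trihydroxy-3-methylphenyl)butan-1-one | CC[C@H](C)C(=O)c1c(O)cc(O)c(C)c1O | intermediate
12 | 1-bromo-3-methylbut-2-ene (prenyl bromide) | CC(C)=CCBr | starting material
13 | (6R)-3,5-dihydroxy-6-methyl-6-(3-methylbut-2-en-1-yl)-2-[(2S)-2-methylbutanoyl]cyclohexa-2,4-dien-1-one | CC[C@H](C)C(=O)C1=C(O)C=C(O)[C@@](C)(CC=C(C)C)C1=O | intermediate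
14 | alkylidene trione (Knoevenagel adduct): 5-hydroxy-2-{[(1S,2R,5R)-2-hydroxy-2-methyl-5-(prop-1-en-2-yl)cyclopentyl]methylidene}-6-methyl-6-(3-methylbut-2-en-1-yl)-4-[(2S)-2-methylbutanoyl]cyclohex-4-ene-1,3-dione; arrangement at the quaternary carbon as in 13 (6S in this numbering); geometry of the exocyclic alkene not defined | C=C(C)[C@@H]1CC[C@@](C)(O)[C@H]1C=C1C(=O)[C@@](C)(CC=C(C)C)C(O)=C(C(=O)[C@@H](C)CC)C1=O | intermediate
15 | (6R)-3,5-dihydroxy-4-{[(1S,2R,5R)-2-hydroxy-2-methyl-5-(prop-1-en-2-yl)cyclopentyl]methyl}-6-methyl-6-(3-methylbut-2-en-1-yl)-2-[(2S)-2-methylbutanoyl]cyclohexa-2,4-dien-1-one (CNP0299585.2) | C=C(C)[C@@H]1CC[C@@](C)(O)[C@H]1CC1=C(O)[C@@](C)(CC=C(C)C)C(=O)C(C(=O)[C@@H](C)CC)=C1O | target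

## Step count and risks

Total step count: 7. Longest linear sequence: 5 steps (steps 1, 2, 3, 4 and 7, from hex-5-en-2-one); the ring A branch has 3 steps (5, 6 and 7).

**Step 2 (key step, proposed new method).**
- What may go wrong: protonation of the rhodium enolate by water before it cyclises, which would give the open-chain conjugate adduct. Transmetalation of the α-substituted alkenylboronate may also be slow, with protodeboronation competing. Enantioface selection may be weaker for an enoate than for an enone. The sense of induction is taken by analogy with aryl transfer and has to be confirmed on the first batch.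
- Fallback, from known reactions only: the same two bonds are made by an auxiliary-controlled cuprate Michael–aldol domino that sets out from 1. 4-Benzyl-1,3-oxazolidin-2-one of the handedness required for 6 is N-acylated with acryloyl chloride (n-BuLi, THF, −78 °C) to the acrylimide 4-benzyl-3-(prop-2-enoyl)-1,3-oxazolidin-2-one F1. Cross-metathesis of F1 with 1 (second-generation Grubbs catalyst, CH2Cl2, 40 °C) gives the oxo-enimide 4-benzyl-3-[(2E)-6-oxohept-2-enoyl]-1,3-oxazolidin-2-one F2. The cuprate from isopropenylmagnesium bromide (2 equiv) and CuBr·SMe2 (THF, −78 to −30 °C) adds to the magnesium-chelated s-cis enimide on the face away from the benzyl group. The magnesium enolate then closes on the free ketone, as in cuprate-triggered Michael–aldol cyclisations of oxo-enimides, to give the imide 4-benzyl-3-{[(1S,2R,5R)-2-hydroxy-2-methyl-5-(prop-1-en-2-yl)cyclopentyl]carbonyl}-1,3-oxazolidin-2-one F3. LiBH4 (THF, MeOH, 0 °C) removes the auxiliary reductively, and the fallback returns to the route at diol 6.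

**Step 6.**
- What may go wrong: absence of facial selectivity is inherent, so at best half of the alkylated material has the (6R) configuration. The two epimers may also co-elute, since their stereocentres lie far apart across a flat enol system. Alkylation at the free ring carbon or on oxygen, and a second prenylation, would lower the yield further. The configuration of each epimer has to be assigned, by X-ray analysis of a crystalline derivative or by correlation with 15.
- Fallback: the separation is moved to the end, where the epimers carry three more stereocentres and a hydrogen-bonding hydroxyl close to C-6. It sets out from 11. Prenylation as in step 6, purified on silica only, gives the C-6 epimer pair 3,5-dihydroxy-6-methyl-6-(3-methylbut-2-en-1-yl)-2-[(2S)-2-methylbutanoyl]cyclohexa-2,4-dien-1-one, the (6RS) mixture F4. Reductive alkylation of F4 with 7 under the conditions of step 7 gives 15 together with the (6S) epimer of 15 F5. The two are separated by preparative reversed-phase HPLC, and the fallback returns to the route at 15.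

**Step 7.**
- What may go wrong: amine-catalysed dehydration of the β-hydroxy aldehyde (elimination of the tertiary hydroxyl through the enamine), retro-aldol opening of ring B, or epimerisation at C-1 before the hindered, α-branched aldehyde has condensed with the trione.
- Fallback: the tertiary hydroxyl is carried as a silyl ether through oxidation and coupling. It sets out from 6. Et3SiOTf (2.5 equiv) and 2,6-lutidine in CH2Cl2 give the bis(triethylsilyl) ether of 6 F6. Swern oxidation ((COCl)2, DMSO, then i-Pr2NEt, −78 to −20 °C), which converts primary triethylsilyl ethers directly into aldehydes and leaves tertiary ones intact, gives (1S,2R,5R)-2-methyl-5-(prop-1-en-2-yl)-2-[(triethylsilyl)oxy]cyclopentane-1-carbaldehyde F7. Reductive alkylation of 13 with F7 under the conditions of step 7 gives the O-triethylsilyl ether of 15 F8. HF·pyridine (THF, 0 °C) removes the silyl group, and the fallback returns to the route at 15.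

**Step 5.**
- What may go wrong: loss of configurational purity at the side-chain centre, by ketene formation from the acid chloride or by AlCl3-promoted enolisation of the aryl ketone; every later compound would then carry an inseparable side-chain epimer.
- Fallback: the ketone is made without a Lewis acid, by adding an aryllithium to a Weinreb amide. It sets out from 9 and 8. MOMCl and i-Pr2NEt (CH2Cl2) convert 9 into 1,3,5-tris(methoxymethoxy)-2-methylbenzene F9. MeNHOMe·HCl and EDC·HCl (CH2Cl2) convert 8 into (2S)-N-methoxy-N,2-dimethylbutanamide F10. Lithiation of F9 between two methoxymethoxy groups (n-BuLi, THF, 0 °C) and addition to F10 give (2S)-2-methyl-1-[2,4,6-tris(methoxymethoxy)-3-methylphenyl]butan-1-one F11. HCl in MeOH at rt removes the three acetals, and the fallback returns to the route at 11.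

## Further compounds

F1 | step 2 | 4-benzyl-3-(prop-2-enoyl)-1,3-oxazolidin-2-one (one enantiomer; auxiliary drawn without its configuration in F1–F3) | C=CC(=O)N1C(Cc2ccccc2)COC1=O
F2 | step 2 | 4-benzyl-3-[(2E)-6-oxohept-2-enoyl]-1,3-oxazolidin-2-one | CC(=O)CC/C=C/C(=O)N1C(Cc2ccccc2)COC1=O
F3 | step 2 | 4-benzyl-3-{[(1S,2R,5R)-2-hydroxy-2-methyl-5-(prop-1-en-2-yl)cyclopentyl]carbonyl}-1,3-oxazolidin-2-one | C=C(C)[C@@H]1CC[C@@](C)(O)[C@H]1C(=O)N1C(Cc2ccccc2)COC1=O
F4 | step 6 | 3,5-dihydroxy-6-methyl-6-(3-methylbut-2-en-1-yl)-2-[(2S)-2-methylbutanoyl]cyclohexa-2,4-dien-1-one, (6RS) epimer mixture | CC[C@H](C)C(=O)C1=C(O)C=C(O)C(C)(CC=C(C)C)C1=O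
F5 | step 6 | (6S)-3,5-dihydroxy-4-{[(1S,2R,5R)-2-hydroxy-2-methyl-5-(prop-1-en-2-yl)cyclopentyl]methyl}-6-methyl-6-(3-methylbut-2-en-1-yl)-2-[(2S)-2-methylbutanoyl]cyclohexa-2,4-dien-1-one (C-6 epimer of 15) | C=C(C)[C@@H]1CC[C@@](C)(O)[C@H]1CC1=C(O)[C@](C)(CC=C(C)C)C(=O)C(C(=O)[C@@H](C)CC)=C1O
F6 | step 7 | bis(triethylsilyl) ether of 6 (both hydroxyls silylated, ring configuration as in 6) | C=C(C)[C@@H]1CC[C@@](C)(O[Si](CC)(CC)CC)[C@H]1CO[Si](CC)(CC)CC
F7 | step 7 | (1S,2R,5R)-2-methyl-5-(prop-1-en-2-yl)-2-[(triethylsilyl)oxy]cyclopentane-1-carbaldehyde | C=C(C)[C@@H]1CC[C@@](C)(O[Si](CC)(CC)CC)[C@H]1C=O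
F8 | step 7 | O-triethylsilyl ether of 15 (tertiary hydroxyl of ring B silylated) | C=C(C)[C@@H]1CC[C@@](C)(O[Si](CC)(CC)CC)[C@H]1CC1=C(O)[C@@](C)(CC=C(C)C)C(=O)C(C(=O)[C@@H](C)CC)=C1O
F9 | step 5 | 1,3,5-tris(methoxymethoxy)-2-methylbenzene | Cc1c(OCOC)cc(OCOC)cc1OCOC
F10 | step 5 | (2S)-N-methoxy-N,2-dimethylbutanamide | CC[C@H](C)C(=O)N(C)OC
F11 | step 5 | (2S)-2-methyl-1-[2,4,6-tris(methoxymethoxy)-3-methylphenyl]butan-1-one | CC[C@H](C)C(=O)c1c(OCOC)cc(OCOC)c(C)c1OCOC
A1 | alternative 1 | (R)-limonene, (4R)-1-methyl-4-(prop-1-en-2-yl)cyclohex-1-ene | CC1=CC[C@@H](CC1)C(C)=C
A2 | alternative 1 | (3R)-6-oxo-3-(prop-1-en-2-yl)heptanal | C=C(C)[C@@H](CC=O)CCC(C)=O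
A3 | alternative 1 | (5S)-2-methyl-5-(prop-1-en-2-yl)cyclopent-1-ene-1-carbaldehyde | C=C(C)[C@@H]1CCC(C)=C1C=O
A4 | alternative 2 | cyclopent-2-en-1-one | O=C1C=CCC1
A5 | alternative 2 | isopropenylmagnesium bromide | C=C(C)[Mg]Br
A6 | alternative 2 | N,N-dimethylmethaniminium iodide (Eschenmoser's salt) | C=[N+](C)C.[I-]
A7 | alternative 2 | (2R,3R)-2-[(dimethylamino)methyl]-3-(prop-1-en-2-yl)cyclopentan-1-one | C=C(C)[C@@H]1CCC(=O)[C@H]1CN(C)C
A8 | alternative 2 | (3S)-2-methylidene-3-(prop-1-en-2-yl)cyclopentan-1-one | C=C(C)[C@@H]1CCC(=O)C1=C
A9 | alternative 3 | (3R)-3,7-dimethyloct-6-en-1-yn-3-ol ((R)-dehydrolinalool) | C#C[C@](C)(O)CCC=C(C)C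
A10 | alternative 3 | (1R,3S)-1-methyl-2-methylidene-3-(prop-1-en-2-yl)cyclopentan-1-ol | C=C(C)[C@@H]1CC[C@@](C)(O)C1=C
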